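**Retrosynthetic overview**

1. The target is disconnected at the C8 ester into a furanose hemiketal core and (E)-N-methylurocanic acid (1-methylimidazole-4-carbaldehyde + malonic acid).
2. Ring C (4,7-oxygen-bridged dihydrofuran hemiketal) comes from a furan: Achmatowicz ring expansion to a bridged hydroxypyranone, exo methyl addition at C7, then pyranose→furanose ring contraction.
3. Ring B (ten-membered) is closed as a [6](2,5)furanophane at C3–C4 by a nickel-hydride reductive α-heteroarylation of an enoate with a tethered bromofuran.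
4. Ring A comes from a catalytic asymmetric Diels–Alder reaction of (E)-4-methylpent-2-enal with a furyl-bearing (E)-diene, telescoped with a Wittig olefination.
5. The diene comes from 5-bromofurfural by catalytic enantioselective pentadienylation with a silane made from 3-methylpenta-1,4-diene. Ring order: A, then B (furan in place), then C (expansion, then contraction).

Locants: ring A = C1, C10, C11 (Me), C12, C13, C14 (iPr); ring B = C1–C10 with C2 (CH2), C3 (CHCO2Me), C4, C5=C6, C7, C8, C9 (CH2). The target is (1R,3R,4R,7S,8S,10R,14R).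

Assumption: C3 lies between the ester and the masked C4 ketone and is epimerisable through ring–chain tautomerism; the target's 3R configuration is taken to be the thermodynamically preferred one and is set by equilibration in step 7 (intermediates are drawn 3R).

**Route**

Step 1
Reactants: 1 3-methylpenta-1,4-diene
Product: 2 tert-butyl(dimethyl)[(2E)-3-methylpenta-2,4-dien-1-yl]silane
Conditions: n-BuLi, TMEDA, THF, −78 → 0 °C; then TBSCl, −78 → 23 °C
Reagents that add atoms: tert-butyldimethylsilyl chloride, CC(C)(C)[Si](C)(C)Cl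
Why: Metalation–silylation: deprotonation of the doubly allylic C–H gives the 3-methylpentadienyl anion, which is silylated at the unhindered terminus (central attack would build a quaternary centre); the geometry of the new C2=C3 bond is erased in step 2.

Step 2
Reactants: 2 tert-butyl(dimethyl)[(2E)-3-methylpenta-2,4-dien-1-yl]silane; 3 5-bromofuran-2-carbaldehyde
Product: 4 tert-butyl{[(1S,3E)-1-(5-bromofuran-2-yl)-4-methylhexa-3,5-dien-1-yl]oxy}dimethylsilane
Conditions: chiral IDPi Brønsted acid (N-triflyl imidodiphosphorimidate on 3,3′-diaryl-BINOL backbones; the enantiomer that gives 8S; 2 mol %), toluene/CH2Cl2, −78 °C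
Reagents that add atoms: none
Why: Proposed new method: the silylated IDPi acts as a chiral silylium Lewis acid that converts 3 into an O-silyl oxocarbenium ion paired with the confined chiral anion, the pentadienylsilane attacks the aldehyde Si face through its terminal ε-carbon (the γ-carbon bears the methyl group, so attack there is blocked) from the s-trans conformer to give the (E)-conjugated diene, and the β-silyl cation returns the TBS group to the catalyst so that the product leaves as its TBS ether with C8 (S) set by the catalyst; the closest known reactions are the IDPi-catalysed asymmetric Hosomi–Sakurai allylation of aldehydes and the ε-selective Lewis-acid addition of 2,4-pentadienylsilanes to aldehydes.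

Step 3
Reactants: 4 tert-butyl{[(1S,3E)-1-(5-bromofuran-2-yl)-4-methylhexa-3,5-dien-1-yl]oxy}dimethylsilane; 5 (2E)-4-methylpent-2-enal
Product: 7 methyl (2E)-3-[(1R,2R,6R)-2-{(2S)-2-(5-bromofuran-2-yl)-2-[(tert-butyldimethylsilyl)oxy]ethyl}-3-methyl-6-(propan-2-yl)cyclohex-3-en-1-yl]prop-2-enoate, via Diels–Alder aldehyde 6 (not isolated)
Conditions: 5 (3 equiv), second-generation MacMillan imidazolidinone (2S,5S)-5-benzyl-2-tert-butyl-3-methylimidazolidin-4-one·TFA (20 mol %), MeCN/H2O 95:5, −10 → 4 °C; excess 5 removed in vacuo; then Ph3P=CHCO2Me, CH2Cl2, 23 °C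
Reagents that add atoms: methyl (triphenylphosphoranylidene)acetate, COC(=O)C=P(c1ccccc1)(c1ccccc1)c1ccccc1
Why: Iminium-catalysed Diels–Alder reaction then Wittig olefination: the benzyl group of the catalyst covers one face of the (E)-iminium ion of 5, so the diene adds endo to the open face (Si at the α-carbon) with its unsubstituted terminus bonding to the hindered isopropyl-bearing β-carbon, which sets C1, C10 and C14 (two side chains cis, isopropyl trans), and the stabilised ylide then gives the (E)-enoate before the α-stereocentre can epimerise.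

Step 4
Reactants: 7 methyl (2E)-3-[(1R,2R,6R)-2-{(2S)-2-(5-bromofuran-2-yl)-2-[(tert-butyldimethylsilyl)oxy]ethyl}-3-methyl-6-(propan-2-yl)cyclohex-3-en-1-yl]prop-2-enoate
Product: 8 TBS-protected furanophane ester (ring B closed; C4–C7 = 2,5-furandiyl; 3-CO2Me; 8-OTBS; 1R,3R,8S,10R,14R)
Conditions: NiBr2·glyme (15 mol %), 4,4′-di-tert-butyl-2,2′-bipyridine (18 mol %), (MeO)2MeSiH, KF, DMA/THF, 23 °C, syringe-pump addition of 7 (final 2 mM)
Reagents that add atoms: none
Why: Proposed new method: a nickel hydride (from NiBr2·glyme, silane and fluoride) adds across the enoate with hydride to C2 to give the C3-bound nickel enolate, the ligated nickel then inserts into the tethered furyl C–Br bond (monovalent to trivalent nickel) and C(sp3)–C(sp2) reductive elimination forms the C3–C4 bond and the ten-membered ring under high dilution, C3 needing no control here because it is equilibrated in step 7; the closest known reactions are intermolecular NiH-catalysed α-selective hydroarylation and hydroalkylation of α,β-unsaturated carbonyl compounds and palladium-catalysed α-arylation of ester enolates.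

Step 5
Reactants: 8 TBS-protected furanophane ester (ring B closed; C4–C7 = 2,5-furandiyl; 3-CO2Me; 8-OTBS; 1R,3R,8S,10R,14R)
Product: 9 furanophane alcohol (8-OH; 1R,3R,8S,10R,14R)
Conditions: TBAF, THF, 0 °C
Reagents that add atoms: none
Why: Fluoride-mediated desilylation frees the furyl carbinol needed for the oxidative rearrangement without touching a stereocentre.

Step 6
Reactants: 9 furanophane alcohol (8-OH; 1R,3R,8S,10R,14R)
Product: 10 bridged hydroxypyranone (4,8-oxygen bridge; 4-OH; 5,6-ene; 7-oxo; 1R,3R,4S,8S,10R,14R)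
Conditions: NBS (1.0 equiv), NaHCO3, THF/H2O 4:1, 0 °C
Reagents that add atoms: water, O
Why: Achmatowicz rearrangement: bromination and hydration of the electron-rich furan (faster than the trisubstituted alkene) opens it to the cis-enedione, whose C4 ketone is captured by the C8 hydroxyl, expanding the five-membered furan to the six-membered hydroxypyranone with C8 retained and C4 fixed by the bridge.

Step 7
Reactants: 10 bridged hydroxypyranone (4,8-oxygen bridge; 4-OH; 5,6-ene; 7-oxo; 1R,3R,4S,8S,10R,14R)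
Product: 12 furanose diol (8-deacyl target; 4,7-oxygen bridge; 4-OH; 8-OH; 1R,3R,4R,7S,8S,10R,14R), via pyranose diol 11 (not isolated)
Conditions: MeMgBr (3 equiv), THF, −78 °C; H2O quench; then CSA (5 mol %), CH2Cl2, 23 °C
Reagents that add atoms: methylmagnesium bromide, C[Mg]Br
Why: Grignard 1,2-addition to the C7 ketone (faster than to the ester at −78 °C) from the exo face opposite the C9–C3 bridge sets C7 with methyl anti to C9, and acid-catalysed ring–chain tautomerism through the hydroxy enone then contracts the pyranose to the furanose hemiketal (oxygen bridge moved from C8 to C7, C4 fixed by the bridge) while the β-keto ester tautomer equilibrates C3 to the more stable epimer.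

Step 8
Reactants: 13 1-methyl-1H-imidazole-4-carbaldehyde; 14 malonic acid
Product: 15 (2E)-3-(1-methyl-1H-imidazol-4-yl)prop-2-enoic acid
Conditions: pyridine, piperidine (cat.), 100 °C
Reagents that add atoms: none
Why: Knoevenagel–Doebner condensation with decarboxylation gives the (E)-acrylic acid.

Step 9
Reactants: 12 furanose diol (8-deacyl target; 4,7-oxygen bridge; 4-OH; 8-OH; 1R,3R,4R,7S,8S,10R,14R); 15 (2E)-3-(1-methyl-1H-imidazol-4-yl)prop-2-enoic acid
Product: 16 CNP0113846.1 (8-O-[(2E)-3-(1-methyl-1H-imidazol-4-yl)prop-2-enoyl] ester of 12; 1R,3R,4R,7S,8S,10R,14R)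
Conditions: DCC, DMAP (cat.), CH2Cl2/DMF, 0 → 23 °C
Reagents that add atoms: none
Why: Steglich esterification acylates only the secondary C8 hydroxyl (the tertiary hemiketal hydroxyl is too hindered), with retention at C8.

**Compound list**

1 | 3-methylpenta-1,4-diene | C=CC(C)C=C | starting material
2 | tert-butyl(dimethyl)[(2E)-3-methylpenta-2,4-dien-1-yl]silane | C=C/C(C)=C/C[Si](C)(C)C(C)(C)C | intermediate
3 | 5-bromofuran-2-carbaldehyde | O=Cc1ccc(Br)o1 | starting material
4 | tert-butyl{[(1S,3E)-1-(5-bromofuran-2-yl)-4-methylhexa-3,5-dien-1-yl]oxy}dimethylsilane | C=C/C(C)=C/C[C@H](O[Si](C)(C)C(C)(C)C)c1ccc(Br)o1 | intermediate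
5 | (2E)-4-methylpent-2-enal | CC(C)/C=C/C=O | starting material
6 | Diels–Alder aldehyde: (1R,2R,6R)-2-{(2S)-2-(5-bromofuran-2-yl)-2-[(tert-butyldimethylsilyl)oxy]ethyl}-3-methyl-6-(propan-2-yl)cyclohex-3-ene-1-carbaldehyde | O=C[C@@H]1[C@@H](C(C)C)CC=C(C)[C@@H]1C[C@H](O[Si](C)(C)C(C)(C)C)c1ccc(Br)o1 | intermediate
7 | methyl (2E)-3-[(1R,2R,6R)-2-{(2S)-2-(5-bromofuran-2-yl)-2-[(tert-butyldimethylsilyl)oxy]ethyl}-3-methyl-6-(propan-2-yl)cyclohex-3-en-1-yl]prop-2-enoate | COC(=O)/C=C/[C@@H]1[C@@H](C(C)C)CC=C(C)[C@@H]1C[C@H](O[Si](C)(C)C(C)(C)C)c1ccc(Br)o1 | intermediate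
8 | TBS-protected furanophane ester (ring B closed; C4–C7 = 2,5-furandiyl; 3-CO2Me; 8-OTBS; 1R,3R,8S,10R,14R) | COC(=O)[C@@H]1C[C@@H]2[C@@H](C(C)C)CC=C(C)[C@@H]2C[C@H](O[Si](C)(C)C(C)(C)C)c2ccc1o2 | intermediate
9 | furanophane alcohol (8-OH; 1R,3R,8S,10R,14R) | COC(=O)[C@@H]1C[C@@H]2[C@@H](C(C)C)CC=C(C)[C@@H]2C[C@H](O)c2ccc1o2 | intermediate
10 | bridged hydroxypyranone (4,8-oxygen bridge; 4-OH; 5,6-ene; 7-oxo; 1R,3R,4S,8S,10R,14R) | COC(=O)[C@@H]1C[C@@H]2[C@@H](C(C)C)CC=C(C)[C@@H]2C[C@@H]2O[C@@]1(O)C=CC2=O | intermediate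
11 | pyranose diol (4,8-oxygen bridge; 4-OH; 7-OH; 7-Me; 1R,3R,4S,7S,8S,10R,14R) | COC(=O)[C@@H]1C[C@@H]2[C@@H](C(C)C)CC=C(C)[C@@H]2C[C@@H]2O[C@@]1(O)C=C[C@]2(C)O | intermediate
12 | furanose diol (8-deacyl target; 4,7-oxygen bridge; 4-OH; 8-OH; 1R,3R,4R,7S,8S,10R,14R) | COC(=O)[C@@H]1C[C@@H]2[C@@H](C(C)C)CC=C(C)[C@@H]2C[C@H](O)[C@]2(C)C=C[C@@]1(O)O2 | intermediate
13 | 1-methyl-1H-imidazole-4-carbaldehyde | Cn1cnc(C=O)c1 | starting material
14 | malonic acid | OC(=O)CC(=O)O | starting material
15 | (2E)-3-(1-methyl-1H-imidazol-4-yl)prop-2-enoic acid | OC(=O)/C=C/c1cn(C)cn1 | intermediate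
16 | CNP0113846.1 (8-O-[(2E)-3-(1-methyl-1H-imidazol-4-yl)prop-2-enoyl] ester of 12; 1R,3R,4R,7S,8S,10R,14R) | COC(=O)[C@@H]1C[C@@H]2[C@@H](C(C)C)CC=C(C)[C@@H]2C[C@H](OC(=O)/C=C/c2cn(C)cn2)[C@]2(C)C=C[C@@]1(O)O2 | target

**Step count and risks**

Total steps: 9. Longest linear sequence: 8 (steps 1–7 and 9; step 8 is a one-step side branch).

The three steps most likely to fail are 4, 2 and 3.

Step 4 (new reductive macrocyclisation). Simple conjugate reduction, hydrodebromination or oligomerisation may outrun closure of the strained furanophane. The fallback sets out from 6 (isolated by stopping step 3 before the ylide is added) and returns at 8, closing the same ring by a Nozaki–Hiyama–Kishi reaction, which is known for this [6](2,5)furanophane ring size. Wittig reaction of 6 with Ph3P=CHOMe gives the methyl enol ether of the one-carbon-homologated aldehyde F7. Hydrolysis (Hg(OAc)2, aqueous THF; then KI) gives 2-[(1R,2R,6R)-2-{(2S)-2-(5-bromofuran-2-yl)-2-[(tert-butyldimethylsilyl)oxy]ethyl}-3-methyl-6-(propan-2-yl)cyclohex-3-en-1-yl]acetaldehyde F8. CrCl2 with catalytic NiCl2 in DMSO/THF at high dilution adds the furyl bromide to the aldehyde and gives the furanophane C3-alcohol F9 (8 with OH in place of CO2Me; C3 epimers). ClCO2Me/pyridine gives the furylic methyl carbonate F10. Palladium-catalysed methoxycarbonylation (Pd(OAc)2, dppf, CO 1 atm, MeOH, 70 °C) of this benzylic-type carbonate gives 8.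

Step 2 (new enantioselective ε-pentadienylation). γ-Attack, low enantioselectivity or acid-induced ionisation of the furyl silyl ether may intervene. The fallback sets out from 3 and returns at 4 by a vinylogous Mukaiyama aldol route. (2E)-2-Methylbut-2-enal is silylated (TBSOTf, Et3N) to the dienol ether tert-butyl(dimethyl){[(1E)-2-methylbuta-1,3-dien-1-yl]oxy}silane F1. Its aldol reaction with 3, promoted by the N-tosyl-tryptophan-derived B-phenyl oxazaborolidinone (the enantiomer that gives the S carbinol), gives (2E,5S)-5-(5-bromofuran-2-yl)-5-hydroxy-2-methylpent-2-enal F2. TBSCl/imidazole gives its silyl ether (2E,5S)-5-(5-bromofuran-2-yl)-5-[(tert-butyldimethylsilyl)oxy]-2-methylpent-2-enal F3. Methylenation with Ph3P=CH2 gives 4 with the E-geometry secured.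

Step 3 (organocatalytic Diels–Alder). The β-isopropyl enal is a sluggish dienophile and the 1,2-disubstituted diene could give regioisomers or lower facial selectivity. The fallback sets out from 4 and returns at 6, replacing catalysis by an auxiliary-controlled, Lewis-acid-chelated cycloaddition. (2E)-4-Methylpent-2-enoic acid (PivCl, Et3N; then lithiated (4S)-4-benzyl-1,3-oxazolidin-2-one) gives the imide (4S)-4-benzyl-3-[(2E)-4-methylpent-2-enoyl]-1,3-oxazolidin-2-one F4. Et2AlCl (CH2Cl2, −78 → −30 °C) with 4 gives the endo adduct (4S)-4-benzyl-3-{[(1R,2R,6R)-2-{(2S)-2-(5-bromofuran-2-yl)-2-[(tert-butyldimethylsilyl)oxy]ethyl}-3-methyl-6-(propan-2-yl)cyclohex-3-en-1-yl]carbonyl}-1,3-oxazolidin-2-one F5; the diene adds anti to the benzyl group of the s-cis chelate. LiBH4 (THF/MeOH) gives [(1R,2R,6R)-2-{(2S)-2-(5-bromofuran-2-yl)-2-[(tert-butyldimethylsilyl)oxy]ethyl}-3-methyl-6-(propan-2-yl)cyclohex-3-en-1-yl]methanol F6 with recovery of the auxiliary. Dess–Martin oxidation gives 6, which continues with the Wittig part of step 3.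

**Further compounds**

F1 | step 2 | tert-butyl(dimethyl){[(1E)-2-methylbuta-1,3-dien-1-yl]oxy}silane | C=C/C(C)=C/O[Si](C)(C)C(C)(C)C
F2 | step 2 | (2E,5S)-5-(5-bromofuran-2-yl)-5-hydroxy-2-methylpent-2-enal | O=C/C(C)=C/C[C@H](O)c1ccc(Br)o1
F3 | step 2 | (2E,5S)-5-(5-bromofuran-2-yl)-5-[(tert-butyldimethylsilyl)oxy]-2-methylpent-2-enal | O=C/C(C)=C/C[C@H](O[Si](C)(C)C(C)(C)C)c1ccc(Br)o1
F4 | step 3 | (4S)-4-benzyl-3-[(2E)-4-methylpent-2-enoyl]-1,3-oxazolidin-2-one | CC(C)/C=C/C(=O)N1[C@@H](Cc2ccccc2)COC1=O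
F5 | step 3 | (4S)-4-benzyl-3-{[(1R,2R,6R)-2-{(2S)-2-(5-bromofuran-2-yl)-2-[(tert-butyldimethylsilyl)oxy]ethyl}-3-methyl-6-(propan-2-yl)cyclohex-3-en-1-yl]carbonyl}-1,3-oxazolidin-2-one | O=C([C@@H]1[C@@H](C(C)C)CC=C(C)[C@@H]1C[C@H](O[Si](C)(C)C(C)(C)C)c1ccc(Br)o1)N1[C@@H](Cc2ccccc2)COC1=O
F6 | step 3 | [(1R,2R,6R)-2-{(2S)-2-(5-bromofuran-2-yl)-2-[(tert-butyldimethylsilyl)oxy]ethyl}-3-methyl-6-(propan-2-yl)cyclohex-3-en-1-yl]methanol | OC[C@@H]1[C@@H](C(C)C)CC=C(C)[C@@H]1C[C@H](O[Si](C)(C)C(C)(C)C)c1ccc(Br)o1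
F7 | step 4 | methyl enol ether of the homologated aldehyde (6 with a 2-methoxyethenyl group in place of CHO; E/Z mixture) | COC=C[C@@H]1[C@@H](C(C)C)CC=C(C)[C@@H]1C[C@H](O[Si](C)(C)C(C)(C)C)c1ccc(Br)o1
F8 | step 4 | 2-[(1R,2R,6R)-2-{(2S)-2-(5-bromofuran-2-yl)-2-[(tert-butyldimethylsilyl)oxy]ethyl}-3-methyl-6-(propan-2-yl)cyclohex-3-en-1-yl]acetaldehyde | O=CC[C@@H]1[C@@H](C(C)C)CC=C(C)[C@@H]1C[C@H](O[Si](C)(C)C(C)(C)C)c1ccc(Br)o1
F9 | step 4 | furanophane C3-alcohol (8 with OH in place of CO2Me at C3; C3 epimers) | OC1C[C@@H]2[C@@H](C(C)C)CC=C(C)[C@@H]2C[C@H](O[Si](C)(C)C(C)(C)C)c2ccc1o2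
F10 | step 4 | furanophane C3 methyl carbonate (C3 epimers) | COC(=O)OC1C[C@@H]2[C@@H](C(C)C)CC=C(C)[C@@H]2C[C@H](O[Si](C)(C)C(C)(C)C)c2ccc1o2
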